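**Retrosynthetic overview**
1. The target is the (E)-enal self-aldol dimer of 12-[(2R,5S,6S)-5-hydroxy-6-methylpiperidin-2-yl]dodecanal; the last step unmasks this aldehyde and lets it self-condense.
2. The monomer (as its dioxolane) comes from N–C6 bond formation: hydrogenative Cbz removal and intramolecular reductive amination of an N-Cbz δ-amino-γ-hydroxy enone, which sets C6 cis.
3. The C2–N and C3–O bonds and both of their stereocentres come from one asymmetric aminohydroxylation of the distal alkene of an achiral sorbyl ketone (key step).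
4. The sorbyl ketone comes from the Weinreb amide of sorbic acid and a C12 Grignard acetal, itself made from 2-(2-bromoethyl)-1,3-dioxolane and 1,9-dibromononane.
5. Ring order: the single piperidine ring is closed once, on the monomer (step 5); dimerisation (step 6) then supplies both rings of the target.

Assumption: compounds 1, 2, 5 and all reagents named are taken as catalogue chemicals. The SMILES is read as two identical all-cis (2S,3S,6R)-2-methyl-6-alkylpiperidin-3-ol rings joined through an (E)-2-alkyl-2-enal.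

**Step 1**
Reactants: 1 2-(2-bromoethyl)-1,3-dioxolane; 2 1,9-dibromononane
Product: 4 2-(11-bromoundecyl)-1,3-dioxolane, via dioxolanylethyl Grignard reagent 3 (not isolated)
Conditions: Mg, THF, 25 °C; then 2 (3 equiv), Li2CuCl4 (3 mol%), THF, −10 → 0 °C
Reagents that add atoms: magnesium, [Mg] (retained only in intermediate 3)
Why: Copper-catalysed Kochi sp3–sp3 coupling of a primary alkyl Grignard reagent with a primary alkyl bromide; the threefold excess of dibromide suppresses double coupling and the acetal is inert.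

**Step 2**
Reactants: 5 sorbic acid
Product: 7 (2E,4E)-N-methoxy-N-methylhexa-2,4-dienamide, via sorbyl imidazolide 6 (not isolated)
Conditions: CDI, CH2Cl2, 0 °C → rt; then MeNH(OMe)·HCl, rt
Reagents that add atoms: 1,1'-carbonyldiimidazole, O=C(n1ccnc1)n1ccnc1 (imidazolyl group retained only in intermediate 6); N,O-dimethylhydroxylamine hydrochloride, CNOC.Cl
Why: Carboxyl activation as the acylimidazole followed by aminolysis (standard Weinreb amide formation) leaves the diene geometry untouched.

**Step 3**
Reactants: 4 2-(11-bromoundecyl)-1,3-dioxolane; 7 (2E,4E)-N-methoxy-N-methylhexa-2,4-dienamide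
Product: 9 (2E,4E)-17-(1,3-dioxolan-2-yl)heptadeca-2,4-dien-6-one, via dioxolanylundecyl Grignard reagent 8 (not isolated)
Conditions: Mg, THF, 45 °C; then 7, THF, −20 → 0 °C; inverse quench into cold aq NH4Cl
Reagents that add atoms: magnesium, [Mg] (retained only in intermediate 8)
Why: Weinreb ketone synthesis, in which chelation of magnesium by the N-methoxy group holds the 1,2-adduct until work-up so over-addition is avoided; the cold buffered quench keeps released MeNH(OMe) from adding to the dienone.

**Step 4**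
Reactants: 9 (2E,4E)-17-(1,3-dioxolan-2-yl)heptadeca-2,4-dien-6-one
Product: 10 benzyl N-[(2S,3S,4E)-17-(1,3-dioxolan-2-yl)-3-hydroxy-6-oxoheptadec-4-en-2-yl]carbamate
Conditions: BnOC(O)NH2 (3.1 equiv), t-BuOCl (3.05 equiv), NaOH (3.05 equiv), K2OsO2(OH)4 (4 mol%), (DHQ)2AQN [hydroquinine anthraquinone-1,4-diyl diether] (5 mol%), n-PrOH–H2O (1:1), 0 °C → rt
Reagents that add atoms: benzyl carbamate, NC(=O)OCc1ccccc1; water, O
Why: Proposed new method: a distal-site- and δ-nitrogen-selective Sharpless-type asymmetric aminohydroxylation of a conjugated 2,4-dienyl ketone, which is not established for this substrate class (closest known reactions: osmium-catalysed asymmetric aminohydroxylation of cinnamates, crotonates and styrenes, and asymmetric dihydroxylation of 2,4-dienoates at the γ,δ-alkene); the electrophilic octavalent osmium imido species should attack only the more electron-rich C2=C3 alkene, suprafacial [3+2] addition to the E-alkene gives the syn amino alcohol, the dihydroquinine ligand directs addition to the α-face, which for a trans-alkene sets (2S,3S) in either binding orientation, and nitrogen should go to the methyl-bearing carbon because the anthraquinone ligand orients the flat enone arm so that its carbon receives oxygen (as the aryl-bearing carbon does in cinnamates with this ligand), which here coincides with the electronic preference for nitrogen at the terminus remote from the acceptor.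

**Step 5**
Reactants: 10 benzyl N-[(2S,3S,4E)-17-(1,3-dioxolan-2-yl)-3-hydroxy-6-oxoheptadec-4-en-2-yl]carbamate
Product: 13 (2S,3S,6R)-6-[11-(1,3-dioxolan-2-yl)undecyl]-2-methylpiperidin-3-ol, via saturated amino ketone 11 (not isolated), via cyclic imine 12 (not isolated)
Conditions: H2 (1 atm), Pd/C (10 wt%), EtOH, rt
Reagents that add atoms: none
Why: One-pot hydrogenation cascade in which Pd/C saturates the enone C=C and hydrogenolyses the Cbz group, the freed amine condenses with the C6 ketone (intramolecular reductive amination, N–C6 bond), and H2 adds to the cyclic imine from the face opposite the C2 methyl group, setting C6 as R and giving the all-cis ring.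

**Step 6**
Reactants: 13 (2S,3S,6R)-6-[11-(1,3-dioxolan-2-yl)undecyl]-2-methylpiperidin-3-ol (2 equiv)
Product: 15 (2E)-2-{10-[(2R,5S,6S)-5-hydroxy-6-methylpiperidin-2-yl]decyl}-14-[(2R,5S,6S)-5-hydroxy-6-methylpiperidin-2-yl]tetradec-2-enal, via free amino aldehyde 14 (not isolated)
Conditions: 1 M aq HCl–THF (1:2), 40 °C; then NaOAc (to pH 5), pyrrolidine (30 mol%), 50 °C; then aq NaOH (pH 11), 0 °C, CH2Cl2 extraction
Reagents that add atoms: water, O
Why: Acid hydrolysis of the dioxolane frees the aldehyde as its piperidinium salt, and pyrrolidine-catalysed enamine aldol self-condensation with dehydration gives the thermodynamically favoured (E)-2-alkyl-2-enal; protonation keeps the hindered ring nitrogens out of the reaction and no stereocentre is touched.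

**Compound list**
1 | 2-(2-bromoethyl)-1,3-dioxolane | BrCCC1OCCO1 | starting material
2 | 1,9-dibromononane | BrCCCCCCCCCBr | starting material
3 | [2-(1,3-dioxolan-2-yl)ethyl]magnesium bromide | Br[Mg]CCC1OCCO1 | intermediate
4 | 2-(11-bromoundecyl)-1,3-dioxolane | BrCCCCCCCCCCCC1OCCO1 | intermediate
5 | sorbic acid, (2E,4E)-hexa-2,4-dienoic acid | C/C=C/C=C/C(=O)O | starting material
6 | (2E,4E)-1-(1H-imidazol-1-yl)hexa-2,4-dien-1-one | C/C=C/C=C/C(=O)n1ccnc1 | intermediate
7 | (2E,4E)-N-methoxy-N-methylhexa-2,4-dienamide | C/C=C/C=C/C(=O)N(C)OC | intermediate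
8 | [11-(1,3-dioxolan-2-yl)undecyl]magnesium bromide | Br[Mg]CCCCCCCCCCCC1OCCO1 | intermediate
9 | (2E,4E)-17-(1,3-dioxolan-2-yl)heptadeca-2,4-dien-6-one | C/C=C/C=C/C(=O)CCCCCCCCCCCC1OCCO1 | intermediate
10 | benzyl N-[(2S,3S,4E)-17-(1,3-dioxolan-2-yl)-3-hydroxy-6-oxoheptadec-4-en-2-yl]carbamate | C[C@H](NC(=O)OCc1ccccc1)[C@@H](O)/C=C/C(=O)CCCCCCCCCCCC2OCCO2 | intermediate
11 | (2S,3S)-2-amino-17-(1,3-dioxolan-2-yl)-3-hydroxyheptadecan-6-one | C[C@H](N)[C@@H](O)CCC(=O)CCCCCCCCCCCC1OCCO1 | intermediate
12 | (2S,3S)-6-[11-(1,3-dioxolan-2-yl)undecyl]-2-methyl-2,3,4,5-tetrahydropyridin-3-ol | C[C@@H]1N=C(CCCCCCCCCCCC2OCCO2)CC[C@@H]1O | intermediate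
13 | (2S,3S,6R)-6-[11-(1,3-dioxolan-2-yl)undecyl]-2-methylpiperidin-3-ol (all-cis) | C[C@@H]1N[C@H](CCCCCCCCCCCC2OCCO2)CC[C@@H]1O | intermediate
14 | 12-[(2R,5S,6S)-5-hydroxy-6-methylpiperidin-2-yl]dodecanal | C[C@@H]1N[C@H](CCCCCCCCCCCC=O)CC[C@@H]1O | intermediate
15 | (2E)-2-{10-[(2R,5S,6S)-5-hydroxy-6-methylpiperidin-2-yl]decyl}-14-[(2R,5S,6S)-5-hydroxy-6-methylpiperidin-2-yl]tetradec-2-enal (CNP0177491.1) | C[C@@H]1N[C@H](CCCCCCCCCCC/C=C(/C=O)CCCCCCCCCC[C@@H]2CC[C@H](O)[C@H](C)N2)CC[C@@H]1O | target

**Step count and risks**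
Total steps: 6. Longest linear sequence: 5 (steps 1, 3, 4, 5, 6).

Most likely to fail, first: step 4, the new aminohydroxylation. The risks are the regioisomer with nitrogen on the allylic carbon, attack at the enone alkene, and base-induced isomerisation of the γ-hydroxy enone to a 1,4-diketone. The fallback uses known chemistry, sets out from Grignard reagent 8 and rejoins the route at 10. Reagent 8 is added to acrolein (THF, −78 °C) to give racemic 14-(1,3-dioxolan-2-yl)tetradec-1-en-3-ol F1, which Dess–Martin periodinane oxidises to 14-(1,3-dioxolan-2-yl)tetradec-1-en-3-one F2. Commercial N-Cbz-L-alaninal and vinylmagnesium bromide (THF, −78 °C, chelation control, anti isomer removed by chromatography) give benzyl N-[(2S,3S)-3-hydroxypent-4-en-2-yl]carbamate F3. Cross-metathesis of F2 with F3 using the second-generation Hoveyda–Grubbs catalyst RuCl2(H2IMes)(=CH–C6H4-2-OiPr) in CH2Cl2 at 40 °C then gives the E-enone 10.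

Second: step 5, the hydrogenation cascade. The risks are hydrogenolysis or redox isomerisation of the free allylic alcohol, hemiketal or furan side products, and incomplete cis control. The fallback sets out from 10 and rejoins at 14, running the reduction with the C3 hydroxyl masked. TBSCl and imidazole in DMF give benzyl N-[(2S,3S,4E)-3-[(tert-butyldimethylsilyl)oxy]-17-(1,3-dioxolan-2-yl)-6-oxoheptadec-4-en-2-yl]carbamate F4. Hydrogenation (H2, Pd(OH)2/C, EtOAc) gives (2S,3S,6R)-3-[(tert-butyldimethylsilyl)oxy]-6-[11-(1,3-dioxolan-2-yl)undecyl]-2-methylpiperidine F5. The aqueous HCl stage of step 6 then removes the silyl ether together with the acetal and delivers 14.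

Third: step 6, unmasking and dimerisation with unprotected amines. The risks are oligomers, aza-Michael adducts and slow condensation in the aqueous medium. The fallback sets out from 13 and rejoins at 15, with the nitrogens masked as carbamates during the condensation. Boc2O (THF, 60 °C) gives tert-butyl (2S,3S,6R)-6-[11-(1,3-dioxolan-2-yl)undecyl]-3-hydroxy-2-methylpiperidine-1-carboxylate F6. PPTS in acetone–H2O at 60 °C gives tert-butyl (2S,3S,6R)-3-hydroxy-2-methyl-6-(12-oxododecyl)piperidine-1-carboxylate F7. Pyrrolidine and benzoic acid (20 mol% each, toluene, rt) give the bis(N-Boc) derivative of the enal dimer F8. TFA in CH2Cl2 at 0 °C followed by aq NaOH work-up gives 15.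

**Further compounds**
F1 | step 4 | 14-(1,3-dioxolan-2-yl)tetradec-1-en-3-ol (racemic) | C=CC(O)CCCCCCCCCCCC1OCCO1
F2 | step 4 | 14-(1,3-dioxolan-2-yl)tetradec-1-en-3-one | C=CC(=O)CCCCCCCCCCCC1OCCO1
F3 | step 4 | benzyl N-[(2S,3S)-3-hydroxypent-4-en-2-yl]carbamate | C[C@H](NC(=O)OCc1ccccc1)[C@@H](O)C=C
F4 | step 5 | benzyl N-[(2S,3S,4E)-3-[(tert-butyldimethylsilyl)oxy]-17-(1,3-dioxolan-2-yl)-6-oxoheptadec-4-en-2-yl]carbamate | C[C@H](NC(=O)OCc1ccccc1)[C@@H](O[Si](C)(C)C(C)(C)C)/C=C/C(=O)CCCCCCCCCCCC2OCCO2
F5 | step 5 | (2S,3S,6R)-3-[(tert-butyldimethylsilyl)oxy]-6-[11-(1,3-dioxolan-2-yl)undecyl]-2-methylpiperidine | C[C@@H]1N[C@H](CCCCCCCCCCCC2OCCO2)CC[C@@H]1O[Si](C)(C)C(C)(C)C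
F6 | step 6 | tert-butyl (2S,3S,6R)-6-[11-(1,3-dioxolan-2-yl)undecyl]-3-hydroxy-2-methylpiperidine-1-carboxylate | C[C@@H]1N(C(=O)OC(C)(C)C)[C@H](CCCCCCCCCCCC2OCCO2)CC[C@@H]1O
F7 | step 6 | tert-butyl (2S,3S,6R)-3-hydroxy-2-methyl-6-(12-oxododecyl)piperidine-1-carboxylate | C[C@@H]1N(C(=O)OC(C)(C)C)[C@H](CCCCCCCCCCCC=O)CC[C@@H]1O
F8 | step 6 | bis(N-Boc) derivative of 15 (both ring nitrogens as tert-butyl carbamates) | C[C@@H]1N(C(=O)OC(C)(C)C)[C@H](CCCCCCCCCCC/C=C(/C=O)CCCCCCCCCC[C@@H]2CC[C@H](O)[C@H](C)N2C(=O)OC(C)(C)C)CC[C@@H]1O
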